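Ring B is closed last, at C6–C7 (eudesmane numbering). C6 is an allylic methylene on the tetrasubstituted C4=C5 alkene of ring A, and C7 is α to the C8 oxygen; the key step therefore joins an allylic bromide at C6 to the enolate of a C8 ketone. In one operation it forms ring B, completes the C15 skeleton and sets C7, whose side chain settles equatorially on the chair fixed by the quaternary C10. The precursor is a single ring A cyclohexene: bromomethyl on C5, methyl on C4, silyl ether at C3 (3S), and on C10 (R) a methyl group and the methyl 2-methyl-4-oxopentanoate chain.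

Key step: step 13

Remark: C11 forms as both epimers in step 10 and becomes sp2 in step 15, so it is left undefined in names and SMILES; eudesmane locants (C1–C15) are used in the explanations; TBS = tert-butyldimethylsilyl, PMB = 4-methoxybenzyl.

Step 1
Reactants: 1 2-methylcyclohexane-1,3-dione
Product: 2 3-isobutoxy-2-methylcyclohex-2-en-1-one
Conditions: i-BuOH, p-TsOH (cat.), PhMe, reflux, Dean–Stark
Reagents that add atoms: 2-methylpropan-1-ol, CC(C)CO
Why: Acid-catalysed condensation of the symmetric 1,3-dione with the alcohol under azeotropic removal of water (vinylogous ester formation) fixes C3–C5 and the C15 methyl of ring A.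

Step 2
Reactants: 2 3-isobutoxy-2-methylcyclohex-2-en-1-one
Product: 3 3-isobutoxy-2,6-dimethylcyclohex-2-en-1-one (racemic)
Conditions: LiN(i-Pr)2, THF, −78 °C; MeI, −78 → 0 °C
Reagents that add atoms: iodomethane, CI
Why: Kinetic deprotonation of a vinylogous ester occurs at the α′ carbon, so enolate alkylation (Stork–Danheiser alkylation) puts the future C14 methyl on the future C10; the racemic centre is erased in step 3.

Step 3
Reactants: 3 3-isobutoxy-2,6-dimethylcyclohex-2-en-1-one; 4 allyl chloroformate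
Product: 5 allyl 5-isobutoxy-2,6-dimethylcyclohexa-1,5-dien-1-yl carbonate
Conditions: LiN(i-Pr)2, TMEDA, THF, −78 °C; then 4, −78 → 0 °C
Reagents that add atoms: allyl chloroformate (4), C=CCOC(=O)Cl
Why: The fully substituted α′ lithium enolate is trapped on oxygen by the hard chloroformate (enolate O-acylation to an allyl enol carbonate), giving an achiral substrate for step 4, and acylation on carbon would feed the same palladium enolate there.

Step 4
Reactants: 5 allyl 5-isobutoxy-2,6-dimethylcyclohexa-1,5-dien-1-yl carbonate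
Product: 6 (R)-6-allyl-3-isobutoxy-2,6-dimethylcyclohex-2-en-1-one
Conditions: Pd2(dba)3 (2.5 mol %), (R)-t-BuPHOX (6 mol %), PhMe, 30 °C
Reagents that add atoms: none
Why: Decarboxylative asymmetric allylic alkylation (Tsuji allylation): zerovalent palladium ionises the allyl carbonate, CO2 is lost, and the allylpalladium enolate recombines under ligand control; by analogy with 2-methylcyclohexanone enolates the (R)-ligand is expected to give the R quaternary centre that becomes C10.

Step 5
Reactants: 7 (tributylstannyl)methanol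
Product: 8 tributyl[(PMB-oxy)methyl]stannane
Conditions: NaH, 4-methoxybenzyl chloride, n-Bu4NI (cat.), THF/DMF, 0 → 23 °C
Reagents that add atoms: 4-methoxybenzyl chloride, COc1ccc(CCl)cc1
Why: Williamson etherification of the primary alkoxide gives a stannane that serves as a protected hydroxymethyl anion equivalent.

Step 6
Reactants: 6 (R)-6-allyl-3-isobutoxy-2,6-dimethylcyclohex-2-en-1-one; 8 tributyl[(PMB-oxy)methyl]stannane
Product: 10 (R)-4-allyl-2,4-dimethyl-3-[(PMB-oxy)methyl]cyclohex-2-en-1-one, via carbinol 9 (not isolated)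
Conditions: 8, n-BuLi, THF, −78 °C; then 6, −78 → −20 °C; then 1 M HCl, THF, 23 °C
Reagents that add atoms: tributyl[(PMB-oxy)methyl]stannane (8), CCCC[Sn](CCCC)(CCCC)COCc1ccc(OC)cc1; water, O
Why: Tin–lithium exchange gives the α-alkoxymethyllithium, which adds 1,2 to the vinylogous ester carbonyl, and acid hydrolysis of the tertiary allylic carbinol transposes the carbonyl (Stork–Danheiser transposition), so the C6 carbon sits on C5 next to the quaternary C10.

Step 7
Reactants: 10 (R)-4-allyl-2,4-dimethyl-3-[(PMB-oxy)methyl]cyclohex-2-en-1-one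
Product: 11 (1S,4R)-4-allyl-2,4-dimethyl-3-[(PMB-oxy)methyl]cyclohex-2-en-1-ol
Conditions: (R)-2-methyl-CBS-oxazaborolidine (0.2 equiv), catecholborane, PhMe, −78 °C
Reagents that add atoms: none
Why: Corey–Bakshi–Shibata reduction, with the α-methylated alkene side as the large group, is expected to set C3 as S under catalyst control, which is needed because the monocycle has no facial bias of its own (C10 carries two groups of similar size), and it turns any minor C10 enantiomer into a separable diastereomer.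

Step 8
Reactants: 11 (1S,4R)-4-allyl-2,4-dimethyl-3-[(PMB-oxy)methyl]cyclohex-2-en-1-ol
Product: 12 {[(1S,4R)-4-allyl-2,4-dimethyl-3-[(PMB-oxy)methyl]cyclohex-2-en-1-yl]oxy}(tert-butyl)dimethylsilane
Conditions: TBSCl, imidazole, DMF, 23 °C
Reagents that add atoms: tert-butyldimethylsilyl chloride, CC(C)(C)[Si](C)(C)Cl
Why: Silyl ether formation on the secondary allylic alcohol gives a C3 protecting group that should withstand the oxidative, basic and hydride conditions up to step 18.

Step 9
Reactants: 12 {[(1S,4R)-4-allyl-2,4-dimethyl-3-[(PMB-oxy)methyl]cyclohex-2-en-1-yl]oxy}(tert-butyl)dimethylsilane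
Product: 14 2-[(1R,4S)-4-(TBS-oxy)-1,3-dimethyl-2-[(PMB-oxy)methyl]cyclohex-2-en-1-yl]acetaldehyde, via diol 13 (not isolated)
Conditions: OsO4 (2 mol %), NaIO4, 2,6-lutidine, dioxane/H2O, 23 °C
Reagents that add atoms: osmium tetroxide, O=[Os](=O)(=O)=O; sodium periodate, [Na+].[O-]I(=O)(=O)=O
Why: Lemieux–Johnson cleavage: dihydroxylation selects the unhindered monosubstituted alkene over the tetrasubstituted ring alkene beside the quaternary carbon, and periodate cleaves the diol to the C8 aldehyde.

Step 10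
Reactants: 14 2-[(1R,4S)-4-(TBS-oxy)-1,3-dimethyl-2-[(PMB-oxy)methyl]cyclohex-2-en-1-yl]acetaldehyde; 15 methyl methacrylate
Product: 16 methyl 5-[(1R,4S)-4-(TBS-oxy)-1,3-dimethyl-2-[(PMB-oxy)methyl]cyclohex-2-en-1-yl]-2-methyl-4-oxopentanoate (both C11 epimers)
Conditions: 3-benzyl-5-(2-hydroxyethyl)-4-methylthiazolium chloride (0.2 equiv), Et3N, 15 (3 equiv), dioxane, 80 °C
Reagents that add atoms: methyl methacrylate (15), C=C(C)C(=O)OC
Why: Stetter reaction: the carbene-derived acyl anion equivalent of the aliphatic aldehyde adds to the unsubstituted β-carbon of the acrylate, forming C7–C8 and the 1,4-keto ester; C11 forms without control.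

Step 11
Reactants: 16 methyl 5-[(1R,4S)-4-(TBS-oxy)-1,3-dimethyl-2-[(PMB-oxy)methyl]cyclohex-2-en-1-yl]-2-methyl-4-oxopentanoate
Product: 17 methyl 5-[(1R,4S)-4-(TBS-oxy)-2-(hydroxymethyl)-1,3-dimethylcyclohex-2-en-1-yl]-2-methyl-4-oxopentanoate
Conditions: DDQ, CH2Cl2/pH 7 buffer, 0 °C
Reagents that add atoms: none
Why: Oxidative cleavage of the PMB ether by DDQ frees the C6 alcohol under neutral conditions that leave the silyl ether, ketone, ester and hindered alkene untouched.

Step 12
Reactants: 17 methyl 5-[(1R,4S)-4-(TBS-oxy)-2-(hydroxymethyl)-1,3-dimethylcyclohex-2-en-1-yl]-2-methyl-4-oxopentanoate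
Product: 18 methyl 5-[(1R,4S)-2-(bromomethyl)-4-(TBS-oxy)-1,3-dimethylcyclohex-2-en-1-yl]-2-methyl-4-oxopentanoate (3S,10R; both C11 epimers)
Conditions: CBr4, PPh3, CH2Cl2, 0 °C
Reagents that add atoms: carbon tetrabromide, BrC(Br)(Br)Br
Why: Appel bromination converts the primary allylic alcohol into the bromide without acid or base, and it draws the open hydroxy ketone out of any ring–chain (hemiketal) equilibrium because only the primary alcohol is activated; the bromide is used at once.

Step 13
Reactants: 18 methyl 5-[(1R,4S)-2-(bromomethyl)-4-(TBS-oxy)-1,3-dimethylcyclohex-2-en-1-yl]-2-methyl-4-oxopentanoate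
Product: 20 methyl (3S,7R,10R)-3-(TBS-oxy)-8-oxoeudesm-4-en-12-oate, via 7-epimer 19 (not isolated)
Conditions: LiN(SiMe3)2 (1.05 equiv), THF (0.02 M), −78 → 0 °C; then NaOMe (0.2 equiv), MeOH, 23 °C
Reagents that add atoms: none
Why: The amide base deprotonates the ketone on its less hindered α-carbon to give the C7 lithium enolate, which displaces the primary allylic bromide at C6 in an SN2 reaction and so forms C6–C7; the closest known reaction type is the intramolecular C-alkylation of a ketone enolate by an allylic halide. Ring B, the only ring formed, closes in the 6-(enolendo)-exo-tet mode. C7 is the only new stereocentre: closure of the Z-enolate through a chair should place C11 equatorial, and the methoxide stage equilibrates the α-centre so that the 7α-epimer 19 should converge on the 7β-epimer 20, whose side chain is equatorial on the ring B chair that the quaternary C10 locks with its methyl axial. The step needs C7 over C9 enolisation, C- over O-alkylation and SN2 over SN2′ attack. A C9 enolate can close only a four-membered ring through carbon and returns by proton exchange with the product ketone, the tight lithium–oxygen bond in THF and the soft allylic bromide keep both enolates from O-alkylation, and the SN2′ terminus C4 is fully substituted. C11 remains a mixture, which does not matter because it becomes sp2 in step 15.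

Step 14
Reactants: 20 methyl (3S,7R,10R)-3-(TBS-oxy)-8-oxoeudesm-4-en-12-oate
Product: 22 (3S,7R,8R,10R)-3-(TBS-oxy)eudesm-4-en-12,8-olide (cis-fused 8β,12-lactone), via hydroxy ester 21 (not isolated)
Conditions: LiBH(s-Bu)3, THF, −78 °C; AcOH; then PPTS (cat.), PhMe, 60 °C
Reagents that add atoms: none
Why: The bulky hydride attacks C8 along the equatorial trajectory on the α-face, away from the axial C10 methyl (diastereoselective ketone reduction), giving the axial 8β-alcohol (8R) cis to the C7 side chain, which then closes to the cis-fused γ-lactone (lactonisation).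

Step 15
Reactants: 22 (3S,7R,8R,10R)-3-(TBS-oxy)eudesm-4-en-12,8-olide
Product: 24 (3S,7R,8R,10R)-3-(TBS-oxy)eudesma-4,11(13)-dien-12,8-olide, via 11-bromo lactone 23 (not isolated)
Conditions: LiN(i-Pr)2, THF, −78 °C; CBr4; AcOH; then DBU, PhMe, 50 °C
Reagents that add atoms: none
Why: Enolate bromination occurs on the convex face of the cis-fused lactone, cis to H7, so the E2 dehydrobromination, which needs an anti hydrogen, can use only C13 and gives the 11(13)-methylene lactone, whereas a selenoxide syn-elimination on this cis-lactone would have H7 within reach and would move the double bond to C7.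

Step 16
Reactants: 24 (3S,7R,8R,10R)-3-(TBS-oxy)eudesma-4,11(13)-dien-12,8-olide
Product: 26 methyl (3S,7R,8R,10R)-3-(TBS-oxy)-8-hydroxyeudesma-4,11(13)-dien-12-oate, via lithium carboxylate 25 (not isolated)
Conditions: LiOH (1.0 equiv), THF/H2O, 23 °C; evaporate; then MeI, DMF, 23 °C
Reagents that add atoms: lithium hydroxide, [Li+].[OH-]; iodomethane, CI
Why: Saponification opens the lactone irreversibly, and SN2 alkylation of the carboxylate with iodomethane gives the methyl ester without an acidic stage, so the cis-hydroxy ester is not driven back to the lactone.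

Step 17
Reactants: 26 methyl (3S,7R,8R,10R)-3-(TBS-oxy)-8-hydroxyeudesma-4,11(13)-dien-12-oate
Product: 27 methyl (3S,7R,8R,10R)-8-acetoxy-3-(TBS-oxy)eudesma-4,11(13)-dien-12-oate
Conditions: Ac2O, DMAP, pyridine, CH2Cl2, 0 → 23 °C
Reagents that add atoms: acetic anhydride, CC(=O)OC(C)=O
Why: DMAP-catalysed acylation of the axial 8β-alcohol, run at once on fresh 26, should outrun relactonisation and fix the open form as the acetate.

Step 18
Reactants: 27 methyl (3S,7R,8R,10R)-8-acetoxy-3-(TBS-oxy)eudesma-4,11(13)-dien-12-oate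
Product: 28 methyl (3S,7R,8R,10R)-8-acetoxy-3-hydroxyeudesma-4,11(13)-dien-12-oate
Conditions: HF·pyridine, pyridine, THF, 0 → 23 °C
Reagents that add atoms: none
Why: Fluoride-mediated desilylation under buffered, non-basic conditions releases the 3β-alcohol while the acetate, the methyl ester and the acrylate survive.

Step 19
Reactants: 28 methyl (3S,7R,8R,10R)-8-acetoxy-3-hydroxyeudesma-4,11(13)-dien-12-oate
Product: 29 methyl (3S,7R,8R,10R)-8-acetoxy-3-(isobutyryloxy)eudesma-4,11(13)-dien-12-oate (target)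
Conditions: (i-PrCO)2O, DMAP, Et3N, CH2Cl2, 23 °C
Reagents that add atoms: isobutyric anhydride, CC(C)C(=O)OC(=O)C(C)C
Why: DMAP-catalysed esterification of the unhindered equatorial allylic 3β-alcohol installs the isobutyrate with retention at C3 and completes the target.

Compound list
1 | 2-methylcyclohexane-1,3-dione | CC1C(=O)CCCC1=O | starting material
2 | 3-isobutoxy-2-methylcyclohex-2-en-1-one | CC(C)COC1=C(C)C(=O)CCC1 | intermediate
3 | 3-isobutoxy-2,6-dimethylcyclohex-2-en-1-one (racemic) | CC(C)COC1=C(C)C(=O)C(C)CC1 | intermediate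
4 | allyl chloroformate | C=CCOC(=O)Cl | starting material
5 | allyl 5-isobutoxy-2,6-dimethylcyclohexa-1,5-dien-1-yl carbonate | C=CCOC(=O)OC1=C(C)CCC(OCC(C)C)=C1C | intermediate
6 | (R)-6-allyl-3-isobutoxy-2,6-dimethylcyclohex-2-en-1-one | C=CC[C@@]1(C)CCC(OCC(C)C)=C(C)C1=O | intermediate
7 | (tributylstannyl)methanol | CCCC[Sn](CCCC)(CCCC)CO | starting material
8 | tributyl[(PMB-oxy)methyl]stannane | CCCC[Sn](CCCC)(CCCC)COCc1ccc(OC)cc1 | intermediate
9 | (6R)-6-allyl-3-isobutoxy-2,6-dimethyl-1-[(PMB-oxy)methyl]cyclohex-2-en-1-ol (carbinol epimers) | C=CC[C@@]1(C)CCC(OCC(C)C)=C(C)C1(O)COCc1ccc(OC)cc1 | intermediate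
10 | (R)-4-allyl-2,4-dimethyl-3-[(PMB-oxy)methyl]cyclohex-2-en-1-one | C=CC[C@@]1(C)CCC(=O)C(C)=C1COCc1ccc(OC)cc1 | intermediate
11 | (1S,4R)-4-allyl-2,4-dimethyl-3-[(PMB-oxy)methyl]cyclohex-2-en-1-ol | C=CC[C@@]1(C)CC[C@H](O)C(C)=C1COCc1ccc(OC)cc1 | intermediate
12 | {[(1S,4R)-4-allyl-2,4-dimethyl-3-[(PMB-oxy)methyl]cyclohex-2-en-1-yl]oxy}(tert-butyl)dimethylsilane | C=CC[C@@]1(C)CC[C@H](O[Si](C)(C)C(C)(C)C)C(C)=C1COCc1ccc(OC)cc1 | intermediate
13 | 3-[(1R,4S)-4-(TBS-oxy)-1,3-dimethyl-2-[(PMB-oxy)methyl]cyclohex-2-en-1-yl]propane-1,2-diol (carbinol epimers) | OCC(O)C[C@@]1(C)CC[C@H](O[Si](C)(C)C(C)(C)C)C(C)=C1COCc1ccc(OC)cc1 | intermediate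
14 | 2-[(1R,4S)-4-(TBS-oxy)-1,3-dimethyl-2-[(PMB-oxy)methyl]cyclohex-2-en-1-yl]acetaldehyde | O=CC[C@@]1(C)CC[C@H](O[Si](C)(C)C(C)(C)C)C(C)=C1COCc1ccc(OC)cc1 | intermediate
15 | methyl methacrylate | C=C(C)C(=O)OC | starting material
16 | methyl 5-[(1R,4S)-4-(TBS-oxy)-1,3-dimethyl-2-[(PMB-oxy)methyl]cyclohex-2-en-1-yl]-2-methyl-4-oxopentanoate (C11 epimers) | COC(=O)C(C)CC(=O)C[C@@]1(C)CC[C@H](O[Si](C)(C)C(C)(C)C)C(C)=C1COCc1ccc(OC)cc1 | intermediate
17 | methyl 5-[(1R,4S)-4-(TBS-oxy)-2-(hydroxymethyl)-1,3-dimethylcyclohex-2-en-1-yl]-2-methyl-4-oxopentanoate (C11 epimers) | COC(=O)C(C)CC(=O)C[C@@]1(C)CC[C@H](O[Si](C)(C)C(C)(C)C)C(C)=C1CO | intermediate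
18 | methyl 5-[(1R,4S)-2-(bromomethyl)-4-(TBS-oxy)-1,3-dimethylcyclohex-2-en-1-yl]-2-methyl-4-oxopentanoate (3S,10R; C11 epimers) | COC(=O)C(C)CC(=O)C[C@@]1(C)CC[C@H](O[Si](C)(C)C(C)(C)C)C(C)=C1CBr | intermediate
19 | methyl (3S,7S,10R)-3-(TBS-oxy)-8-oxoeudesm-4-en-12-oate (7α side chain; C11 epimers) | COC(=O)C(C)[C@@H]1CC2=C(C)[C@@H](O[Si](C)(C)C(C)(C)C)CC[C@]2(C)CC1=O | intermediate
20 | methyl (3S,7R,10R)-3-(TBS-oxy)-8-oxoeudesm-4-en-12-oate (3β-OTBS, 7β side chain, 10β-methyl; C11 epimers) | COC(=O)C(C)[C@H]1CC2=C(C)[C@@H](O[Si](C)(C)C(C)(C)C)CC[C@]2(C)CC1=O | intermediate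
21 | methyl (3S,7R,8R,10R)-3-(TBS-oxy)-8-hydroxyeudesm-4-en-12-oate (8β-OH; C11 epimers) | COC(=O)C(C)[C@H]1CC2=C(C)[C@@H](O[Si](C)(C)C(C)(C)C)CC[C@]2(C)C[C@H]1O | intermediate
22 | (3S,7R,8R,10R)-3-(TBS-oxy)eudesm-4-en-12,8-olide (cis-fused; C11 epimers) | O=C1O[C@@H]2C[C@@]3(C)CC[C@H](O[Si](C)(C)C(C)(C)C)C(C)=C3C[C@@H]2C1C | intermediate
23 | (3S,7S,8R,10R,11R)-11-bromo-3-(TBS-oxy)eudesm-4-en-12,8-olide (Br cis to H7) | O=C1O[C@@H]2C[C@@]3(C)CC[C@H](O[Si](C)(C)C(C)(C)C)C(C)=C3C[C@@H]2[C@@]1(C)Br | intermediate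
24 | (3S,7R,8R,10R)-3-(TBS-oxy)eudesma-4,11(13)-dien-12,8-olide | C=C1C(=O)O[C@@H]2C[C@@]3(C)CC[C@H](O[Si](C)(C)C(C)(C)C)C(C)=C3C[C@H]12 | intermediate
25 | lithium (3S,7R,8R,10R)-3-(TBS-oxy)-8-hydroxyeudesma-4,11(13)-dien-12-oate | [Li+].[O-]C(=O)C(=C)[C@H]1CC2=C(C)[C@@H](O[Si](C)(C)C(C)(C)C)CC[C@]2(C)C[C@H]1O | intermediate
26 | methyl (3S,7R,8R,10R)-3-(TBS-oxy)-8-hydroxyeudesma-4,11(13)-dien-12-oate | C=C(C(=O)OC)[C@H]1CC2=C(C)[C@@H](O[Si](C)(C)C(C)(C)C)CC[C@]2(C)C[C@H]1O | intermediate
27 | methyl (3S,7R,8R,10R)-8-acetoxy-3-(TBS-oxy)eudesma-4,11(13)-dien-12-oate | C=C(C(=O)OC)[C@H]1CC2=C(C)[C@@H](O[Si](C)(C)C(C)(C)C)CC[C@]2(C)C[C@H]1OC(C)=O | intermediate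
28 | methyl (3S,7R,8R,10R)-8-acetoxy-3-hydroxyeudesma-4,11(13)-dien-12-oate | C=C(C(=O)OC)[C@H]1CC2=C(C)[C@@H](O)CC[C@]2(C)C[C@H]1OC(C)=O | intermediate
29 | methyl (3S,7R,8R,10R)-8-acetoxy-3-(isobutyryloxy)eudesma-4,11(13)-dien-12-oate (CNP0127901.1) | C=C(C(=O)OC)[C@H]1CC2=C(C)[C@@H](OC(=O)C(C)C)CC[C@]2(C)C[C@H]1OC(C)=O | target

Total step count: 19. Longest linear sequence: 18 (steps 1–4 and 6–19; step 5 is a one-step branch).

Steps most likely to fail

Step 13 (ring closure). Alkylation on the enolate oxygen, or enolisation toward C9 that exchanges too slowly, would divert material from C–C bond formation. If the equatorial preference of the α-branched side chain next to the carbonyl is small, equilibration at C7 would also not converge fully. The fallback forms the same C6–C7 bond by a reversible aldol closure and sets C7 by kinetic protonation. It sets out from 17: oxidation of the allylic alcohol with MnO2 (CH2Cl2) should give the enal methyl 5-[(1R,4S)-4-(TBS-oxy)-2-formyl-1,3-dimethylcyclohex-2-en-1-yl]-2-methyl-4-oxopentanoate F1. An intramolecular aldol condensation (pyrrolidine, AcOH, PhMe, 60 °C), in which only the six-membered adduct can dehydrate, should give the dienone methyl (3S,10R)-3-(TBS-oxy)-8-oxoeudesma-4,6-dien-12-oate F2. Conjugate reduction of the C6=C7 bond with [(Ph3P)CuH]6 (PhMe, then aqueous NH4Cl) generates the C7 enolate regiospecifically, and axial protonation on the α-face comes back to the route at 20.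

Step 10 (Stetter coupling). Addition of the acyl anion equivalent to the α-substituted acrylate may be slow, so that self-condensation of the aldehyde takes over. The fallback builds the chain from a methyl ketone enolate instead and sets out from 12: Tsuji–Wacker oxidation of the allyl group (PdCl2, CuCl, O2, DMF/H2O) should give the methyl ketone 1-[(1R,4S)-4-(TBS-oxy)-1,3-dimethyl-2-[(PMB-oxy)methyl]cyclohex-2-en-1-yl]propan-2-one F3. Kinetic deprotonation on the methyl side (LiN(i-Pr)2, THF, −78 °C) and alkylation with methyl 2-bromopropanoate form C7–C11 and come back to the route at 16.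

Step 15 (methylene lactone). Bromination on the concave face, or base-induced migration of the exocyclic double bond into conjugation, would erase C7. The fallback replaces the halide by an alcohol and sets out from 22: hydroxylation of the lactone enolate (LiN(i-Pr)2, THF, −78 °C; 2-(phenylsulfonyl)-3-phenyloxaziridine) on the convex face should give (3S,7S,8R,10R,11R)-11-hydroxy-3-(TBS-oxy)eudesm-4-en-12,8-olide F4. Dehydration with SOCl2 in pyridine at 0 °C, an anti elimination for which again only C13 offers a hydrogen, comes back to the route at 24.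

Further compounds
F1 | step 13 | methyl 5-[(1R,4S)-4-(TBS-oxy)-2-formyl-1,3-dimethylcyclohex-2-en-1-yl]-2-methyl-4-oxopentanoate (C11 epimers) | COC(=O)C(C)CC(=O)C[C@@]1(C)CC[C@H](O[Si](C)(C)C(C)(C)C)C(C)=C1C=O
F2 | step 13 | methyl (3S,10R)-3-(TBS-oxy)-8-oxoeudesma-4,6-dien-12-oate (C11 epimers) | COC(=O)C(C)C1=CC2=C(C)[C@@H](O[Si](C)(C)C(C)(C)C)CC[C@]2(C)CC1=O
F3 | step 10 | 1-[(1R,4S)-4-(TBS-oxy)-1,3-dimethyl-2-[(PMB-oxy)methyl]cyclohex-2-en-1-yl]propan-2-one | CC(=O)C[C@@]1(C)CC[C@H](O[Si](C)(C)C(C)(C)C)C(C)=C1COCc1ccc(OC)cc1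
F4 | step 15 | (3S,7S,8R,10R,11R)-11-hydroxy-3-(TBS-oxy)eudesm-4-en-12,8-olide (OH cis to H7) | O=C1O[C@@H]2C[C@@]3(C)CC[C@H](O[Si](C)(C)C(C)(C)C)C(C)=C3C[C@@H]2[C@@]1(C)O
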